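The ratio of enzyme charged to impurity charged, 1.21 in the flask, we call the cover ratio. If impurity takes enzyme one for one, as we read the runs, a share 17.2% of the flask's enzyme outlasts it, and we expect a ratio of one to be the crossing between a reaction that stops and one that slows.

| flask | starting material | second substrate | enzyme | impurity | remark |
|---|---|---|---|---|---|
| Sunday's | 0.039 M | 1.1 equiv | 0.01 mol% | 4.8 µM | run made earlier |
| Thursday's | 0.087 M | 1.1 equiv | 0.01 mol% | 4.8 µM | run made earlier |
| Monday's | 0.058 M | 2.2 equiv | 0.01 mol% | 4.8 µM | run made earlier |
| flask | 0.058 M | 1.10 equiv | 0.01 mol% | 4.8 µM |  |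

- Sunday's (time / h: product / %): 1.33: 13; 4.00: 27; 8.00: 29; 10.0: 29; 15.0: 30; 20.0: 33
- Thursday's (time / h: product / %): 1.33: 36; 4.00: 60; 8.00: 78; 10.0: 84; 15.0: 89; 20.0: 92
- Monday's (time / h: product / %): 1.50: 40; 3.00: 59; 6.00: 77; 10.0: 86; 20.0: 96

(scatter of a reading: 1.5 percentage points)



Starting concentration is the first setting: at fixed loading it moves [enzyme] while [impurity] stays. By hand, Sunday's ratio of 0.812 lies below one and Thursday's 1.81 above it. The readings follow: Sunday's product stands at 29% after 8.00 h and 33% after 20.0 h, while Thursday's reaches 92%.

Second substrate leaves the ratio alone. By hand, doubling its charge multiplies [second substrate] at 50% conversion by 2.83, which is what a first-order rate would gain. Monday's run, doubled at the flask's ratio, reads 40% at 1.50 h, 59% at 3.00 h and 96% at 20.0 h.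

Loading moves the ratio directly, to 12.1 at 0.1 mol%. The surplus of enzyme over impurity then goes from 1.00 µM to 53.2 µM, so our own reckoning gives a factor of 53.2.

1. factor on the rate of making product when 50% of the starting material are converted if second substrate is charged twice over
2. factor on the rate when 50% of the starting material are converted if enzyme is charged at 0.1 mol% instead

The forecast, for which impurity “acts as a near-stoichiometric poison”, gives 3.8 and 32; its enzyme factor is lower than ours.

The simulation gives 4.89 and 43.7.

    starting material + enzyme ⇌ starting complex (K = 21.0 L mol⁻¹, k = 31800 L mol⁻¹ min⁻¹)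
    ternary complex → enzyme + product (k = 142 min⁻¹)
    starting material + starting complex → spent catalyst B (k = 0.0298 L mol⁻¹ min⁻¹)
    enzyme + impurity → spent catalyst A (k = 5020 L mol⁻¹ min⁻¹)
    second substrate + starting complex ⇌ ternary complex (K = 15.0 L mol⁻¹, k = 15100 L mol⁻¹ min⁻¹)

Doubling second substrate gains more than the first-order 2.83. The flask's apparent order in second substrate at 50% conversion is 3.4, and the same run without the falling back of ternary complex to second substrate + starting complex gives 0.98, so this falling back accounts for a part of the excess order. In the flask after 200 h, with impurity at 0% of its charge, spent catalyst A holds 82.8% of the catalyst charged, and the inverse cover ratio is 82.6%.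

The earlier runs and the new flask were generated by integration on assumed constants; noise was put on by code.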